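(The readings are simulated for an exercise; scatter was added.)

**The amounts.** Each flask takes one substrate charge, fed over 30 h into the coupling partner, and I count in fractions of that charge.

| flask | substrate | coupling partner | remark | time |
|---|---|---|---|---|
| midnight | 0.050 M (fed, over 30 h) | 1.8 equiv | the very flask that is asked about, followed so far |  |
| winter | 0.050 M (fed, over 30 h) | 2.7 equiv | run made earlier |  |
| flask | 0.050 M (fed, over 30 h) | 1.80 equiv |  | 15 d |

- midnight (time / h: bis adduct / %, side product / %): 2.50: 0, 0; 8.00: 4.2, 3.5; 12.0: 5.4, 4.2; 20.0: 6.9, 9.7; 30.0: 7.6, 14.9
- winter (time / d: bis adduct / %, side product / %): 2.00: 9.1, 20.2; 4.00: 9.2, 25.9; 6.00: 10.8, 27.7; 8.00: 8.7, 27.9; 10.0: 8.6, 25.2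

(readings scatter by 1 percentage point)

- percentages count the whole charge, also what has not yet gone in
- the reaction counts as stopped when no species that holds the substrate changes by six tenths of a point or more over the second half of the time

1. at 15 d, what has stopped the reaction, if anything has (it is still moving / forward and back rates have come level / the coupling partner has run out first / all of the substrate has reacted)
2. how much bis adduct there is at 15 d, in percent of the substrate charged
3. how much side product there is at 15 d, in percent of the substrate charged

**An odd pair.** I take a bis adduct to hold two partners and a side product one. Averaged over the winter readings from 6.00 d on, side product plus twice bis adduct reads 45.7% of the substrate charge; I call this the bound partner. Yet the winter flask got 2.7 equiv of partner, and over those readings its products barely move.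

**Clearing it.** Stalled products with partner unaccounted for suggest that partner left by a path holding no substrate. Suppose it consumes itself, at a rate in the square of its own concentration. On that supposition, once that loss dominates, its late level falls as one over time, whatever partner was charged. So I carry the bound partner unchanged to this flask, with the same substrate charge and feed, at 1.80 equiv. With bis adduct near its last midnight reading, 7.6%, side product comes to 30.5%, and I expect lost partner, not equilibrium, to end it.

**The forecast.** The forecast, which parts from me on the stop, says forward and back rates have come level, with bis adduct 6% and side product 30%, since “the plateau looks like equilibrium”.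

**The result.** At 15 d the flask gives: the coupling partner has run out first, bis adduct 8.11%, side product 26.3%. Its bound partner is 42.5%, against my 45.7%.

    substrate + coupling partner → first product (k = 0.00300 L mol⁻¹ s⁻¹)
    coupling partner + first product → bis adduct (k = 0.00110 L mol⁻¹ s⁻¹)
    first product → side product (k = 1.30 × 10⁻⁵ s⁻¹)
    2 coupling partner → homo dimer (k = 6.80 × 10⁻⁴ L mol⁻¹ s⁻¹)

At 0.0592 d in this flask the coupling partner, the limiting reagent, is used 16 times as fast into homo dimer as into first product. At 15.0 d in this flask, 0% of it is left beside 66% of the substrate.

**Second flask.** A neighbour flask takes 0.085 M of substrate at the same equivalents; if I assume that it binds the same partner per volume, my bound partner becomes 26.9% of its charge. The computed neighbour has side product 20.2% and bis adduct 7.13%, so 34.4%: above my figure, but less than in this flask.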